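**Retrosynthetic overview**

1. Numbering as in germacranolides: C1 hemiketal carbon, C4 methyl carbinol carbon, C5=C6 enol-lactone alkene (C6 = butenolide gamma-carbon), C7=C11 butenolide alkene, C8 ester-bearing carbon, C10 CH(CH3), C12 lactone carbonyl, C13 CH2OAc; the oxolane is O/C1/C2/C3/C4.
2. Feature used: in the oxolane the oxygen-bearing C4 is allylic to the enol-lactone alkene C5=C6, so C4–O plus C5=C6–O(lactone) is a hydrated 1-acyloxy-allene, and the hemiketal carbon C1 lies 1,4 to C4. A ten-membered gamma-keto allene (C1=O, C4=C5=C6) can therefore close the oxolane, set C4 from the allene axis, fix C1 through the one-atom bridge and create the (5E)-alkylidene butenolide in one hydrative step.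
3. Disconnections: C8 ester and C13 acetate (end game); oxolane C4–O/C1–OH by gold-catalysed transannular hydrative cyclisation (last ring); ten-membered carbocycle by anionic acetylenic oxy-Cope ring expansion of a cis-7-vinyl-7a-propynyl tetrahydrobenzofuran-2-one (C3–C4 made, C1–C6 of a temporary cyclohexane broken).
4. That bicycle comes from furan-3,4-diyldimethanol: side chain by Stetter reaction, C8 by asymmetric transfer hydrogenation, C10 by trans-methylation of a lactone, cyclohexanone by Friedel-Crafts acylation of the furan, C1 by vinyl addition, butenolide by singlet-oxygen oxidation of the furan and propynyl Grignard addition (C6).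
5. Ring order: furan (bought), cyclohexane (temporary), butenolide (from the furan), ten-membered carbocycle (cyclohexane opened), oxolane.

Key step: step 13

Remark: TBS = tert-butyldimethylsilyl, TMS = trimethylsilyl; furan-3,4-diyldimethanol is assumed to be purchasable; atom labels C1 to C13 in the step texts are the positions the atoms take in the target, while compound names use systematic locants.

Step 1
Reactants: 1 furan-3,4-diyldimethanol
Product: 2 [4-(TBSOCH2)furan-3-yl]methanol
Conditions: NaH (1.0 equiv), THF, 0 °C; then TBSCl (1.0 equiv), 0 °C to rt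
Reagents that add atoms: tert-butyldimethylsilyl chloride, CC(C)(C)[Si](C)(C)Cl
Why: O-silylation of the monosodium alkoxide of a symmetrical diol, which should stop at the mono-ether because the sparingly soluble mono-alkoxide is silylated before a second deprotonation; no stereocentre is formed.

Step 2
Reactants: 2 [4-(TBSOCH2)furan-3-yl]methanol
Product: 3 4-(TBSOCH2)furan-3-carbaldehyde
Conditions: MnO2 (10 equiv), CH2Cl2, rt
Reagents that add atoms: none
Why: MnO2 oxidation of a heteroaryl carbinol to the aldehyde, which leaves the furan and the silyl ether untouched.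

Step 3
Reactants: 3 4-(TBSOCH2)furan-3-carbaldehyde; 4 methyl acrylate
Product: 5 methyl 4-[4-(TBSOCH2)furan-3-yl]-4-oxobutanoate
Conditions: 3-benzyl-5-(2-hydroxyethyl)-4-methylthiazolium chloride (20 mol%), Et3N, EtOH, 75 °C
Reagents that add atoms: none
Why: Stetter reaction: the thiazolylidene-derived Breslow intermediate of the heteroaryl aldehyde adds in 1,4 fashion to the acrylate and should give the 1,4-keto ester that carries C8, C9, C10 and C1.

Step 4
Reactants: 5 methyl 4-[4-(TBSOCH2)furan-3-yl]-4-oxobutanoate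
Product: 7 (5S)-5-[4-(TBSOCH2)furan-3-yl]oxolan-2-one, via hydroxy ester 6 (not isolated)
Conditions: RuCl[(S,S)-TsDPEN](p-cymene) (1 mol%), HCO2H/Et3N (5:2), EtOAc, 30 °C; then PPTS (cat.), toluene, 60 °C
Reagents that add atoms: none
Why: Noyori asymmetric transfer hydrogenation of a heteroaryl alkyl ketone, for which the (S,S) catalyst should give the (S)-carbinol (C8) as it does with acetophenones and 4-aryl-4-oxobutanoates, followed by acid-catalysed lactonisation of the gamma-hydroxy ester.

Step 5
Reactants: 7 (5S)-5-[4-(TBSOCH2)furan-3-yl]oxolan-2-one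
Product: 8 (3R,5S)-3-methyl-5-[4-(TBSOCH2)furan-3-yl]oxolan-2-one
Conditions: LiN(i-Pr)2 (1.1 equiv), THF, −78 °C; then CH3I, −78 °C
Reagents that add atoms: iodomethane, CI
Why: Alkylation of a butyrolactone enolate, which takes place on the face anti to the C5 substituent and should give the trans-3,5 lactone, so that the 3R centre (C10) is set by C8.

Step 6
Reactants: 8 (3R,5S)-3-methyl-5-[4-(TBSOCH2)furan-3-yl]oxolan-2-one
Product: 11 (2R,4S)-4-(TBSO)-2-methyl-4-[4-(TBSOCH2)furan-3-yl]butanoic acid, via lithium carboxylate 9 (not isolated), via silyl ester 10 (not isolated)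
Conditions: LiOH, THF/H2O, rt, evaporate; TBSCl (2.5 equiv), imidazole, DMF, rt; K2CO3, MeOH/THF/H2O, 0 °C; citric acid work-up
Reagents that add atoms: lithium hydroxide, [Li+].[OH-]; tert-butyldimethylsilyl chloride, CC(C)(C)[Si](C)(C)Cl
Why: Saponification, exhaustive silylation of the carboxylate salt and selective methanolysis of the labile silyl ester is the standard way to hold a gamma-hydroxy acid open as its silyl ether; neither stereocentre is involved.

Step 7
Reactants: 11 (2R,4S)-4-(TBSO)-2-methyl-4-[4-(TBSOCH2)furan-3-yl]butanoic acid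
Product: 13 (4S,6R)-4-(TBSO)-3-(TBSOCH2)-6-methyl-5,6-dihydro-1-benzofuran-7(4H)-one, via mixed anhydride 12 (not isolated)
Conditions: (CF3CO)2O (1.5 equiv), CH2Cl2, 0 °C to rt
Reagents that add atoms: none
Why: Intramolecular Friedel-Crafts acylation of the electron-rich furan by the mixed trifluoroacetic anhydride, which can only reach the free alpha-position next to the side chain (six-membered ring), as in the closure of 4-(3-furyl)butanoic acids to tetrahydrobenzofuran-7-ones.

Step 8
Reactants: 13 (4S,6R)-4-(TBSO)-3-(TBSOCH2)-6-methyl-5,6-dihydro-1-benzofuran-7(4H)-one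
Product: 14 (4S,6R,7R)-4-(TBSO)-3-(TBSOCH2)-7-ethenyl-6-methyl-4,5,6,7-tetrahydro-1-benzofuran-7-ol
Conditions: CH2=CHMgBr (3 equiv), CeCl3 (3 equiv), THF, −78 °C; aq. NH4Cl
Reagents that add atoms: vinylmagnesium bromide, C=C[Mg]Br
Why: 1,2-Addition of the vinylcerium reagent (CeCl3 suppresses enolisation of the aryl ketone), which should take place on the carbonyl face anti to the adjacent methyl group as in 2-alkylcyclohexanones and 2-alkyl-1-tetralones and so give the 7R carbinol (C1) with vinyl trans and hydroxyl cis to the methyl group.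

Step 9
Reactants: 14 (4S,6R,7R)-4-(TBSO)-3-(TBSOCH2)-7-ethenyl-6-methyl-4,5,6,7-tetrahydro-1-benzofuran-7-ol
Product: 15 (4S,6R,7R)-4-(TBSO)-3-(TBSOCH2)-7-ethenyl-6-methyl-7-(TMSO)-4,5,6,7-tetrahydro-1-benzofuran
Conditions: N-(trimethylsilyl)imidazole (3 equiv), CH2Cl2, rt
Reagents that add atoms: N-(trimethylsilyl)imidazole, C[Si](C)(C)n1ccnc1
Why: Neutral O-silylation of the tertiary alcohol, which protects the acid-labile 2-furyl vinyl carbinol against Achmatowicz-type rearrangement in step 10 and makes the C1 oxygen a non-chelating polar group for step 11.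

Step 10
Reactants: 15 (4S,6R,7R)-4-(TBSO)-3-(TBSOCH2)-7-ethenyl-6-methyl-7-(TMSO)-4,5,6,7-tetrahydro-1-benzofuran
Product: 16 (4S,6R,7R)-4-(TBSO)-3-(TBSOCH2)-7-ethenyl-7a-hydroxy-6-methyl-7-(TMSO)-5,6,7,7a-tetrahydro-1-benzofuran-2(4H)-one (both 7a epimers)
Conditions: O2, tetraphenylporphyrin (1 mol%), i-Pr2NEt (2 equiv), visible light, CH2Cl2, −78 °C
Reagents that add atoms: dioxygen (as singlet oxygen), O=O
Why: [4+2] cycloaddition of singlet oxygen to the furan and base-induced Kornblum-DeLaMare fragmentation of the endoperoxide at its only C–H terminus, which should give the 5-hydroxybutenolide with the carbonyl at C12 and the lactol at C6 (both lactol epimers serve).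

Step 11
Reactants: 16 (4S,6R,7R)-4-(TBSO)-3-(TBSOCH2)-7-ethenyl-7a-hydroxy-6-methyl-7-(TMSO)-5,6,7,7a-tetrahydro-1-benzofuran-2(4H)-one
Product: 19 (4S,6R,7R,7aS)-4-(TBSO)-3-(TBSOCH2)-7-ethenyl-7-hydroxy-6-methyl-7a-(prop-1-ynyl)-5,6,7,7a-tetrahydro-1-benzofuran-2(4H)-one, via hydroxy acid 17 (not isolated), via TMS ether 18 (not isolated)
Conditions: CH3C≡CMgBr (3.5 equiv), THF, −78 to 0 °C; aq. NH4Cl; then citric acid, MeOH, rt
Reagents that add atoms: 1-propynylmagnesium bromide, CC#C[Mg]Br
Why: Grignard addition to a lactol (pseudo-acid): the first equivalent opens it to the (Z)-keto carboxylate and the alkynyl reagent then adds to the C6 ketone axially and anti to the axial C1–OTMS bond (Felkin-Anh polar model, both effects reinforcing), which should place propynyl cis to vinyl, before acidification closes the butenolide and citric acid in methanol removes only the tertiary TMS ether.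

Step 12
Reactants: 19 (4S,6R,7R,7aS)-4-(TBSO)-3-(TBSOCH2)-7-ethenyl-7-hydroxy-6-methyl-7a-(prop-1-ynyl)-5,6,7,7a-tetrahydro-1-benzofuran-2(4H)-one
Product: 21 (8S,10R)-8,13-bis(TBSO)-1-oxogermacra-4,5,7(11)-trien-12,6-olide with an (M) allene C4=C5=C6, via potassium enolate 20 (not isolated)
Conditions: KN(SiMe3)2 (1.1 equiv), 18-crown-6 (1.5 equiv), THF, −78 to −20 °C; AcOH, −78 °C
Reagents that add atoms: none
Why: Anionic oxy-Cope rearrangement of a 1-en-5-yn-3-olate (acetylenic oxy-Cope): the lactone C–O bond must lie in the butenolide plane, so propynyl is axial and gauche to the equatorial vinyl group, C3 bonds to C4 on the side of C1 while C1–C6 breaks, the temporary cyclohexane is expanded to the ten-membered ring and the (7R,7aS) centres are translated into the (M) allene axis.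

Step 13
Reactants: 21 (8S,10R)-8,13-bis(TBSO)-1-oxogermacra-4,5,7(11)-trien-12,6-olide, (M) allene
Product: 22 (1R,4S,8S,10R,5E)-1,4-epoxy-1-hydroxy-8,13-bis(TBSO)germacra-5,7(11)-dien-12,6-olide
Conditions: Ph3PAuNTf2 (5 mol%), THF/H2O (10:1), 0 °C to rt
Reagents that add atoms: water, O
Why: Proposed new method: the cationic phosphine-gold catalyst (monovalent gold) should bind the electron-richer C4=C5 bond of the acyloxy-allene on its exterior face, and the C1 oxygen (as the gem-diol formed in the wet solvent, or as the carbonyl oxygen whose oxocarbenium ion is then taken up by water) should add to C4 anti to gold, after which protodeauration of the C5 alkenylgold with retention gives the hemiketal and the conjugated alkylidene butenolide. The closest known reaction types are the gold-catalysed exo-hydroalkoxylation of gamma-hydroxy allenes to 2-alkenyl oxolanes, which runs by anti addition with axis-to-centre chirality transfer, and the gold- or silver-catalysed attack of ketone oxygen on allenes; new here are the transannular setting and the lactone-bearing allene. The oxolane closes in the 5-exo-trig mode, oxygen onto the allene terminus C4 with C5=C6 left exocyclic to the new ring. C4 is set by the (M) axis of the allene, because within the ten-membered ring the C1 oxygen can reach the C4 p-orbital only from the side on which C7 lies, and C1 follows from C4 because a one-oxygen bridge across the ring can only be cis. The step needs regioselectivity for C4 over the electrophilic central carbon C5 and it needs C4 to end cis to C7 across C5=C6: the first rests on the 1,4 distance between C1 and C4 and on the tertiary, oxygen-stabilised allyl cation character that gold induces at C4, the second on anti addition followed by stereoretentive protodeauration.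

Step 14
Reactants: 22 (1R,4S,8S,10R,5E)-1,4-epoxy-1-hydroxy-8,13-bis(TBSO)germacra-5,7(11)-dien-12,6-olide
Product: 23 (1R,4S,8S,10R,5E)-1,4-epoxy-1,8,13-trihydroxygermacra-5,7(11)-dien-12,6-olide
Conditions: HF·pyridine, pyridine, THF, 0 °C to rt
Reagents that add atoms: none
Why: Fluoride-mediated cleavage of both TBS ethers under pyridine-buffered conditions, which should leave the tertiary hemiketal, the allylic C4–O bond and the enol lactone intact.

Step 15
Reactants: 23 (1R,4S,8S,10R,5E)-1,4-epoxy-1,8,13-trihydroxygermacra-5,7(11)-dien-12,6-olide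
Product: 24 (1R,4S,8S,10R,5E)-13-acetoxy-1,4-epoxy-1,8-dihydroxygermacra-5,7(11)-dien-12,6-olide
Conditions: AcCl (1.05 equiv), 2,4,6-collidine, CH2Cl2, −78 °C
Reagents that add atoms: acetyl chloride, CC(Cl)=O
Why: Kinetically controlled acylation with acetyl chloride and a hindered pyridine base, which should select the primary allylic C13 hydroxyl over the hindered secondary C8 hydroxyl and the unreactive tertiary hemiketal hydroxyl.

Step 16
Reactants: 25 (tert-butyldimethylsilyloxy)acetaldehyde; 26 ethyl 2-(triphenylphosphoranylidene)propanoate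
Product: 27 ethyl (E)-4-(TBSO)-2-methylbut-2-enoate
Conditions: CH2Cl2, rt
Reagents that add atoms: none
Why: Wittig olefination with a stabilised alpha-branched ylide, which gives the (E)-trisubstituted enoate.

Step 17
Reactants: 27 ethyl (E)-4-(TBSO)-2-methylbut-2-enoate
Product: 28 (E)-4-(TBSO)-2-methylbut-2-enoic acid
Conditions: LiOH, THF/MeOH/H2O, 0 °C to rt; then 1 M HCl to pH 3
Reagents that add atoms: lithium hydroxide, [Li+].[OH-]
Why: Saponification of the ethyl ester; the primary TBS ether and the alkene geometry are not affected.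

Step 18
Reactants: 24 (1R,4S,8S,10R,5E)-13-acetoxy-1,4-epoxy-1,8-dihydroxygermacra-5,7(11)-dien-12,6-olide; 28 (E)-4-(TBSO)-2-methylbut-2-enoic acid
Product: 29 (1R,4S,8S,10R,5E)-13-acetoxy-1,4-epoxy-1-hydroxy-8-[(E)-4-(TBSO)-2-methylbut-2-enoyloxy]germacra-5,7(11)-dien-12,6-olide
Conditions: DCC (1.5 equiv), DMAP (0.3 equiv), CH2Cl2, 0 °C to rt
Reagents that add atoms: none
Why: Steglich esterification of the secondary C8 hydroxyl (the tertiary hemiketal hydroxyl does not react), which proceeds by acyl transfer to oxygen and therefore keeps the 8S configuration.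

Step 19
Reactants: 29 (1R,4S,8S,10R,5E)-13-acetoxy-1,4-epoxy-1-hydroxy-8-[(E)-4-(TBSO)-2-methylbut-2-enoyloxy]germacra-5,7(11)-dien-12,6-olide
Product: 30 (1R,4S,8S,10R,5E)-13-acetoxy-1,4-epoxy-1-hydroxy-8-[(E)-4-hydroxy-2-methylbut-2-enoyloxy]germacra-5,7(11)-dien-12,6-olide (target)
Conditions: HF·pyridine, pyridine, THF, 0 °C
Reagents that add atoms: none
Why: Buffered fluoride cleavage of the last silyl ether, which should leave the acetate, the enoate, the hemiketal and the enol lactone untouched and give the target.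

**Compound list**

1 | furan-3,4-diyldimethanol | OCc1cocc1CO | starting material
2 | [4-(TBSOCH2)furan-3-yl]methanol | OCc1cocc1CO[Si](C)(C)C(C)(C)C | intermediate
3 | 4-(TBSOCH2)furan-3-carbaldehyde | O=Cc1cocc1CO[Si](C)(C)C(C)(C)C | intermediate
4 | methyl acrylate | C=CC(=O)OC | starting material
5 | methyl 4-[4-(TBSOCH2)furan-3-yl]-4-oxobutanoate | COC(=O)CCC(=O)c1cocc1CO[Si](C)(C)C(C)(C)C | intermediate
6 | methyl (4S)-4-hydroxy-4-[4-(TBSOCH2)furan-3-yl]butanoate (not isolated) | COC(=O)CC[C@H](O)c1cocc1CO[Si](C)(C)C(C)(C)C | intermediate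
7 | (5S)-5-[4-(TBSOCH2)furan-3-yl]oxolan-2-one | O=C1CC[C@H](O1)c1cocc1CO[Si](C)(C)C(C)(C)C | intermediate
8 | (3R,5S)-3-methyl-5-[4-(TBSOCH2)furan-3-yl]oxolan-2-one | O=C1[C@H](C)C[C@H](O1)c1cocc1CO[Si](C)(C)C(C)(C)C | intermediate
9 | lithium (2R,4S)-4-hydroxy-2-methyl-4-[4-(TBSOCH2)furan-3-yl]butanoate (not isolated) | [Li+].[O-]C(=O)[C@H](C)C[C@H](O)c1cocc1CO[Si](C)(C)C(C)(C)C | intermediate
10 | TBS (2R,4S)-4-(TBSO)-2-methyl-4-[4-(TBSOCH2)furan-3-yl]butanoate (not isolated) | CC(C)(C)[Si](C)(C)OC(=O)[C@H](C)C[C@H](O[Si](C)(C)C(C)(C)C)c1cocc1CO[Si](C)(C)C(C)(C)C | intermediate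
11 | (2R,4S)-4-(TBSO)-2-methyl-4-[4-(TBSOCH2)furan-3-yl]butanoic acid | OC(=O)[C@H](C)C[C@H](O[Si](C)(C)C(C)(C)C)c1cocc1CO[Si](C)(C)C(C)(C)C | intermediate
12 | mixed anhydride of 11 with trifluoroacetic acid (not isolated) | O=C(OC(=O)[C@H](C)C[C@H](O[Si](C)(C)C(C)(C)C)c1cocc1CO[Si](C)(C)C(C)(C)C)C(F)(F)F | intermediate
13 | (4S,6R)-4-(TBSO)-3-(TBSOCH2)-6-methyl-5,6-dihydro-1-benzofuran-7(4H)-one | O=C1[C@H](C)C[C@H](O[Si](C)(C)C(C)(C)C)c2c(CO[Si](C)(C)C(C)(C)C)coc12 | intermediate
14 | (4S,6R,7R)-4-(TBSO)-3-(TBSOCH2)-7-ethenyl-6-methyl-4,5,6,7-tetrahydro-1-benzofuran-7-ol | C=C[C@@]1(O)[C@H](C)C[C@H](O[Si](C)(C)C(C)(C)C)c2c(CO[Si](C)(C)C(C)(C)C)coc12 | intermediate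
15 | (4S,6R,7R)-4-(TBSO)-3-(TBSOCH2)-7-ethenyl-6-methyl-7-(TMSO)-4,5,6,7-tetrahydro-1-benzofuran | C=C[C@@]1(O[Si](C)(C)C)[C@H](C)C[C@H](O[Si](C)(C)C(C)(C)C)c2c(CO[Si](C)(C)C(C)(C)C)coc12 | intermediate
16 | (4S,6R,7R)-4-(TBSO)-3-(TBSOCH2)-7-ethenyl-7a-hydroxy-6-methyl-7-(TMSO)-5,6,7,7a-tetrahydro-1-benzofuran-2(4H)-one (7a epimers) | C=C[C@@]1(O[Si](C)(C)C)[C@H](C)C[C@H](O[Si](C)(C)C(C)(C)C)C2=C(CO[Si](C)(C)C(C)(C)C)C(=O)OC12O | intermediate
17 | ring-opened (Z)-hydroxy acid: cyclohexane with C1(OTMS)(vinyl), C6(OH)(propynyl), C8 OTBS, C10 methyl and the exocyclic C7=C11(CH2OTBS)CO2H unit (not isolated) | C=C[C@@]1(O[Si](C)(C)C)[C@H](C)C[C@H](O[Si](C)(C)C(C)(C)C)/C(=C(\CO[Si](C)(C)C(C)(C)C)/C(O)=O)[C@@]1(O)C#CC | intermediate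
18 | (4S,6R,7R,7aS)-4-(TBSO)-3-(TBSOCH2)-7-ethenyl-6-methyl-7a-(prop-1-ynyl)-7-(TMSO)-5,6,7,7a-tetrahydro-1-benzofuran-2(4H)-one (not isolated) | C=C[C@@]1(O[Si](C)(C)C)[C@H](C)C[C@H](O[Si](C)(C)C(C)(C)C)C2=C(CO[Si](C)(C)C(C)(C)C)C(=O)O[C@]12C#CC | intermediate
19 | (4S,6R,7R,7aS)-4-(TBSO)-3-(TBSOCH2)-7-ethenyl-7-hydroxy-6-methyl-7a-(prop-1-ynyl)-5,6,7,7a-tetrahydro-1-benzofuran-2(4H)-one | C=C[C@@]1(O)[C@H](C)C[C@H](O[Si](C)(C)C(C)(C)C)C2=C(CO[Si](C)(C)C(C)(C)C)C(=O)O[C@]12C#CC | intermediate
20 | potassium C1–C2 enolate of 21 (not isolated) | [K+].C[C@@H]1C[C@H](O[Si](C)(C)C(C)(C)C)C2=C(CO[Si](C)(C)C(C)(C)C)C(=O)OC2=[C@]=C(C)C/C=C1/[O-] | intermediate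
21 | (8S,10R)-8,13-bis(TBSO)-1-oxogermacra-4,5,7(11)-trien-12,6-olide, (M) allene C4=C5=C6 | C[C@@H]1C[C@H](O[Si](C)(C)C(C)(C)C)C2=C(CO[Si](C)(C)C(C)(C)C)C(=O)OC2=[C@]=C(C)CCC1=O | intermediate
22 | (1R,4S,8S,10R,5E)-1,4-epoxy-1-hydroxy-8,13-bis(TBSO)germacra-5,7(11)-dien-12,6-olide | CC(C)(C)[Si](C)(C)OCC1=C2/C(=C\[C@]3(C)CC[C@@](O)(O3)[C@H](C)C[C@@H]2O[Si](C)(C)C(C)(C)C)OC1=O | intermediate
23 | (1R,4S,8S,10R,5E)-1,4-epoxy-1,8,13-trihydroxygermacra-5,7(11)-dien-12,6-olide | OCC1=C2/C(=C\[C@]3(C)CC[C@@](O)(O3)[C@H](C)C[C@@H]2O)OC1=O | intermediate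
24 | (1R,4S,8S,10R,5E)-13-acetoxy-1,4-epoxy-1,8-dihydroxygermacra-5,7(11)-dien-12,6-olide | CC(=O)OCC1=C2/C(=C\[C@]3(C)CC[C@@](O)(O3)[C@H](C)C[C@@H]2O)OC1=O | intermediate
25 | (tert-butyldimethylsilyloxy)acetaldehyde | CC(C)(C)[Si](C)(C)OCC=O | starting material
26 | ethyl 2-(triphenylphosphoranylidene)propanoate | CCOC(=O)C(C)=P(c1ccccc1)(c1ccccc1)c1ccccc1 | starting material
27 | ethyl (E)-4-(TBSO)-2-methylbut-2-enoate | CCOC(=O)/C(C)=C/CO[Si](C)(C)C(C)(C)C | intermediate
28 | (E)-4-(TBSO)-2-methylbut-2-enoic acid | OC(=O)/C(C)=C/CO[Si](C)(C)C(C)(C)C | intermediate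
29 | (1R,4S,8S,10R,5E)-13-acetoxy-1,4-epoxy-1-hydroxy-8-[(E)-4-(TBSO)-2-methylbut-2-enoyloxy]germacra-5,7(11)-dien-12,6-olide | CC(=O)OCC1=C2/C(=C\[C@]3(C)CC[C@@](O)(O3)[C@H](C)C[C@@H]2OC(=O)/C(C)=C/CO[Si](C)(C)C(C)(C)C)OC1=O | intermediate
30 | (1R,4S,8S,10R,5E)-13-acetoxy-1,4-epoxy-1-hydroxy-8-[(E)-4-hydroxy-2-methylbut-2-enoyloxy]germacra-5,7(11)-dien-12,6-olide (CNP0154520.2) | CC(=O)OCC1=C2/C(=C\[C@]3(C)CC[C@@](O)(O3)[C@H](C)C[C@@H]2OC(=O)/C(C)=C/CO)OC1=O | target

**Step count and risks**

Total steps: 19. Longest linear sequence: 17 (steps 1 to 15, 18 and 19).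

The three steps most likely to fail:

First, step 13, which bears the label. The gold-allene complex may lose its axial information through a planar gold-allyl cation before the C–O bond forms, water or the C1 oxygen may add to the electrophilic central allene carbon C5 instead of C4, or protodeauration may be slow. The fallback uses known chemistry and sets out from 21. Electrophile-induced hydrative cyclisation with N-iodosuccinimide (NaHCO3, MeCN/H2O, 0 °C; anti iodo-alkoxylation of allenes by internal oxygen nucleophiles is established) should give the C5-iodo hemiketal F1. Stereoretentive reduction of the alkenyl iodide (Pd(PPh3)4, Bu3SnH, THF) then returns to the route at 22.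

Second, step 12. The alkoxide may fragment into an enone and a furanolate (retro-aldol mode) and recombine at C6 instead of C4 (a formal 1,3-shift), or the amide base or the enolate may add to the electrophilic allene of the product. The fallback removes the anion and sets out from 18, isolated by leaving out the citric acid treatment of step 11. The neutral thermal siloxy-Cope rearrangement (1,2-dichlorobenzene, 170 °C, base-washed glass) should give the TMS enol ether F2. Mild methanolysis (citric acid, MeOH, 0 °C) converts it into 21, where the route is rejoined.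

Third, step 8. Poor facial selectivity in the vinyl addition, or enolisation, would pass on the C1 epimer, which would misdirect the propynyl addition of step 11 and stop the rearrangement of step 12. The fallback sets out from 13. Corey-Chaykovsky methylenation with dimethylsulfoxonium methylide (Me3S(O)I, NaH, DMSO), which delivers the CH2 group equatorially under thermodynamic control, should give the spiro-epoxide F3 with its oxygen cis to the methyl group. One-carbon homologation with an excess of dimethylsulfonium methylide (Me3SI, n-BuLi, THF, −10 °C to rt) opens the epoxide at CH2 and eliminates to the vinyl carbinol, which is 14.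

Further compounds
F1 | step 13 | C5-iodo derivative of 22 (iodine on the exocyclic alkene carbon, cis to the lactone oxygen) | CC(C)(C)[Si](C)(C)OCC1=C2/C(=C(/I)\[C@]3(C)CC[C@@](O)(O3)[C@H](C)C[C@@H]2O[Si](C)(C)C(C)(C)C)OC1=O
F2 | step 12 | TMS enol ether (C1–C2) of 21 | C[C@@H]1C[C@H](O[Si](C)(C)C(C)(C)C)C2=C(CO[Si](C)(C)C(C)(C)C)C(=O)OC2=[C@]=C(C)C/C=C1/O[Si](C)(C)C
F3 | step 8 | spiro-epoxide of 13 at the former carbonyl carbon (oxirane oxygen cis to the methyl group) | C1O[C@@]12[C@H](C)C[C@H](O[Si](C)(C)C(C)(C)C)c3c(CO[Si](C)(C)C(C)(C)C)coc23
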